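Open the books.

all flasks: free monomer 0.10 M (fed, over 1.0 h)
- beta: protic impurity 0.050 M; initiator 1.1 mol%; run made earlier; the fed solution adds 0.20 times the starting volume
- eta: protic impurity 0.050 M; initiator 4.2 mol%; run made earlier; the fed solution adds 0.20 times the starting volume
- flask: protic impurity 0.0500 M; initiator 2.1 mol%; the fed solution adds 0.20 times the starting volume; time 1.0 h

| run | time / min | monomer in chains / % | free monomer / % |
|---|---|---|---|
| beta | 15.0 | 4 | 22 |
| beta | 30.0 | 8 | 42 |
| beta | 40.0 | 7 | 51 |
| beta | 60.0 | 25 | 73 |
| beta | 80.0 | 26 | 60 |
| eta | 15.0 | 4 | 21 |
| eta | 30.0 | 18 | 37 |
| eta | 40.0 | 21 | 41 |
| eta | 60.0 | 35 | 60 |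
| eta | 80.0 | 47 | 48 |

(each reading ± 2 percentage points)

- every charge counts on the volume at the start, and the solution that is fed holds the whole dose
- the average divides the monomer in chains by the number of chains, living and dead together; two radicals that join make one chain
- the earlier runs do not show the number of chains; that part of a forecast is a guess
- percentages count the whole charge, also what has not yet gone in

- average number of monomer units in a chain (living and dead chains, two that joined counted as one) at 1.0 h
- part of the free monomer that has reacted at 1.0 h

The flask receives its free monomer over 1.0 h, so at the asked time the charge is in and can be booked entry by entry. The loading of 2.1 mol% lies near the geometric middle of beta's 1.1 mol% and eta's 4.2 mol%, so the readings of those runs at 60.0 min are averaged in that way. The first entry, free monomer, comes to 66.2% of the charge, and this reckoning therefore puts the reacted part at 33.8%. The second entry, monomer in chains, comes to 29.6%. The remaining 4.2 percentage points has to be held against a scatter of 2 points on each reading.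

The chains need a book of their own, and the earlier runs do not show them, so a zero of the scale has to serve. Suppose that one initiator splits into two radicals and that radicals join two at a time, by termination by combination, so that each initiator spent gives one chain. Call the chains per monomer charged, with every initiator having given one, the chain ceiling: 2.10%. Monomer in chains over this ceiling gives 14.1 units as a mark, and initiator still unspent at the asked time leaves fewer chains and a greater length.

The forecast gave 13 units (range 3 to 35) and 31% reacted (range 26% to 36%), with the remark: “Incomplete decomposition raises this, while transfer to the large impurity excess lowers it.” Both of its numbers stand a little below this reckoning.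

The flask gives 16.6 units and 32.6% reacted.

    initiator → 2 initiating radical (k = 0.0240 min⁻¹)
    free monomer + initiating radical → growing radical + monomer in chains (k = 6.00 × 10⁵ L mol⁻¹ min⁻¹)
    free monomer + growing radical → monomer in chains + growing radical, rate k3*[growing radical]*[free monomer] (k = 55000 L mol⁻¹ min⁻¹)
    2 growing radical → dead chain (k = 8.00 × 10⁶ L mol⁻¹ s⁻¹)
    protic impurity + free monomer → quenched substrate (k = 0.0650 L mol⁻¹ min⁻¹)

In this flask the half-life of initiator by its own loss, 0.48 h, is shorter than the 1.0 h of the run, and 24% of the initiator is left at that time. The 26.7% of monomer in chains gives 12.7 units over the full ceiling, but 16.7 over its spent part, beside the 16.6 found. The same flask read at 4.0 h has 0.32% of its initiator left, so nearly all of it is spent, and 54.2% over the full ceiling gives 25.8 units. The computed result there is 25.9 units, with 74.0% reacted.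

Readings and results are simulated with constants of no real substance; the scatter is artificial.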